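The target in these flasks is a passing intermediate, so the number to count is how many of its lifetimes fit into the time you wait. Here are the flasks, the earlier readings and the questions.

| flask | starting material | coupling partner | remark | time |
|---|---|---|---|---|
| cedar | 0.0015 M | 0.034 M | run made earlier |  |
| oak | 0.0015 M | 0.045 M | run made earlier |  |
| eta | 0.0015 M | 0.0225 M |  | 8.0 h |
| theta | 0.0050 M | 0.0225 M |  | 8.0 h |
| gamma | 0.015 M | 0.0225 M |  | 8.0 h |
| epsilon | 0.050 M | 0.0225 M |  | 8.0 h |

| cedar: time / min | cedar: target / % | oak: time / min | oak: target / % |
|---|---|---|---|
| 20.0 | 29.2 | 8.00 | 15.8 |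
| 40.0 | 42.1 | 15.0 | 27.2 |
| 60.0 | 45.2 | 25.0 | 36.4 |
| 80.0 | 44.5 | 50.0 | 47.5 |
| 90.0 | 42.3 | 90.0 | 43.1 |

(each reading ± 0.5 percentage points)

- [target] at the end for eta, theta, gamma, epsilon, in this order
- how that number moves from the first to the last of them (rises, then falls / falls all the way / hardly changes / rises all the way / falls, then rises)

- "hardly changes" means that all values lie within two and a half points (for a concentration: within two and a half percent of the largest)

Read the ladder from cedar. The first reading, taken as first-order growth, gives a formation constant k_f of about 0.0173 min⁻¹, a reading that ignores any target lost by then. That is a half-life of 40.1 min. The cedar readings peak near 60.0 min, and if you take making as equal to losing there, k_f times the starting material still present, reckoned from k_f, divided by the 45.2 % of target gives a loss constant k_l of about 0.0136 min⁻¹, a half-life of 51.1 min. Both of these cedar rungs sit far below the top rung, the wait t of 8.0 h, and my count of target lifetimes in that wait, n = k_l t, is 6.51. Because the wait is long against that half-life, you keep about 0.149 % of any target standing at the start of the wait, so by my reckoning the end value follows the late feed rather than the early yield. That feed should grow with the charge while coupling partner lasts, but epsilon holds less coupling partner than starting material, which makes the partner its likely limiting reagent, and I expect the feed in epsilon to stop when the partner is used up. I therefore commit to a rise and then a fall, without a row of my own.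

The forecast gives 2.000 × 10⁻⁵ M, 1.000 × 10⁻⁴ M, 4.000 × 10⁻⁴ M and 1.400 × 10⁻⁴ M, and its shape is "rises, then falls"; it reckons that after the wait “target decay has cut everything to near zero”.

The flasks give 2.56 × 10⁻⁵ M, 9.35 × 10⁻⁵ M, 3.93 × 10⁻⁴ M and 1.14 × 10⁻⁴ M, so the row rises, then falls.

    starting material + coupling partner → target, rate k1*[starting material]*[coupling partner]^0.5 (k = 0.00190 L⁰·⁵ mol⁻⁰·⁵ s⁻¹)
    target → over-reaction product (k = 1.90 × 10⁻⁴ s⁻¹)
    2 coupling partner → homo dimer (k = 0.00200 L mol⁻¹ s⁻¹)

In eta at the asked time, the target's half-life by its loss step is 1.0 h, shorter than the 8.0 h, which counts 5.47 lifetimes, and target is then made at 0.178 of the rate at which it is used. In epsilon, coupling partner stands at 0 % at 4.00 h, and the part of n for the stretch up to 8.00 h is 3.25, while target falls from 3.53 % to 0.229 %, a fall of 2.74 lifetimes.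

The earlier runs and the new flask were computed on assumed constants, and the scatter is random.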